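Ring A is disconnected at C4–C5 and C2–C3 (labdane numbering). The quaternary C4 with its methyl and carbonyl carbon (C19) is the α-carbon of methacrolein and C3 its β-carbon. C2, C1, C10 and C5 are the terminal 1,3-diene of an acyclic E,E-trienyne that already carries the ring B carbons (C6–C9, C17, C20) and C11–C14 as a butynyl chain. One catalytic enantioselective Diels–Alder union closes ring A and sets C4 and C5, with the formyl group cis to the C5 chain. Ring B then closes by cation–olefin cyclisation from C10, the cation-inert alkyne is carbometalated to the E-allylic alcohol, and acetylation finishes the target.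

Key step: step 5

Remark: the target is 4S,5R,10S (ester β, 5-H α, C10 methyl β), so the cycloadduct required is the (1S,2R)-aldehyde with formyl and chain cis.
Assumption: the oxazaborolidinium catalyst from (S)-diphenylprolinol is taken to direct the diene to the re face of the methacrolein α-carbon (formyl C–H···O binding model); the mirror-image catalyst is equally accessible if the opposite sense is found.

Step 1
Reactants: 1 geranyl bromide [(2E)-1-bromo-3,7-dimethylocta-2,6-diene]; 2 1-(trimethylsilyl)propyne
Product: 4 trimethyl[(5E)-6,10-dimethylundeca-5,9-dien-1-yn-1-yl]silane, via 3-lithio-1-(trimethylsilyl)propyne 3 (not isolated)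
Conditions: 2, n-BuLi, THF, −78 → −20 °C; then 1, −78 °C → rt
Reagents that add atoms: none
Why: Propargylic lithiation of the silylpropyne followed by SN2 alkylation of the primary allylic bromide should give the 1,5-enyne, the silyl group blocking the alkyne terminus and the 2E olefin of the geranyl unit remaining untouched.

Step 2
Reactants: 4 trimethyl[(5E)-6,10-dimethylundeca-5,9-dien-1-yn-1-yl]silane
Product: 6 (2E,6E)-2,6-dimethyl-11-(trimethylsilyl)undeca-2,6-dien-10-ynal, via allylic alcohol 5 (not isolated)
Conditions: SeO2 (0.5 equiv), t-BuOOH, salicylic acid (cat.), CH2Cl2, 0 °C → rt, stopped at partial conversion; aqueous work-up, then crude with MnO2, CH2Cl2, rt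
Reagents that add atoms: selenium dioxide, O=[Se]=O; tert-butyl hydroperoxide, CC(C)(C)OO
Why: Riley allylic oxidation (ene reaction then [2,3]-shift) should attack the E-methyl of the terminal isopropylidene group in preference to the internal olefin, and MnO2 then takes the allylic alcohol on to the E-enal without affecting the silylalkyne.

Step 3
Reactants: 6 (2E,6E)-2,6-dimethyl-11-(trimethylsilyl)undeca-2,6-dien-10-ynal
Product: 7 trimethyl[(5E,9E)-6,10-dimethyldodeca-5,9,11-trien-1-yn-1-yl]silane
Conditions: Ph3PCH3Br, KOtBu, THF, 0 °C; then 6, 0 °C → rt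
Reagents that add atoms: methyltriphenylphosphonium bromide, C[P+](c1ccccc1)(c1ccccc1)c1ccccc1.[Br-]
Why: Wittig methylenation of the unhindered enal should give the terminal 1,3-diene with the E geometry of the trisubstituted olefin retained, while the silyl group keeps the alkyne inert to the basic ylide.

Step 4
Reactants: 7 trimethyl[(5E,9E)-6,10-dimethyldodeca-5,9,11-trien-1-yn-1-yl]silane
Product: 8 (5E,9E)-6,10-dimethyldodeca-5,9,11-trien-1-yne
Conditions: K2CO3 (cat.), MeOH, rt; used promptly, stored cold
Reagents that add atoms: none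
Why: Methoxide-mediated protodesilylation of an alkynylsilane is mild enough to leave the acid- and heat-sensitive diene unchanged.

Step 5
Reactants: 8 (5E,9E)-6,10-dimethyldodeca-5,9,11-trien-1-yne; 9 methacrolein (2-methylprop-2-enal)
Product: 10 (1S,2R)-1,3-dimethyl-2-[(3E)-3-methyloct-3-en-7-yn-1-yl]cyclohex-3-ene-1-carbaldehyde (formyl cis to the chain)
Conditions: (S)-3,3-diphenyl-1-(2-methylphenyl)tetrahydro-1H,3H-pyrrolo[1,2-c][1,3,2]oxazaborole (20 mol %) protonated with HN(SO2CF3)2 (17 mol %), 9 (3 equiv), CH2Cl2, −78 → −40 °C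
Reagents that add atoms: none
Why: The oxazaborolidinium ion binds methacrolein at boron in the s-trans form with a formyl C–H···O contact, and the activated enal undergoes a concerted, asynchronous [4+2] cycloaddition in which its β-carbon (C3) bonds ahead to the unsubstituted diene terminus C2 and its α-carbon (C4) to the alkyl-bearing terminus C5. The closest known reaction type is the oxazaborolidinium-catalysed Diels–Alder reaction of 2-methylacrolein with acyclic alkyl-substituted 1,3-dienes. Ring A closes as a six-membered ring by suprafacial two-bond union of the two components (C2–C3 and C4–C5), leaving the C1=C10 olefin. C4 is set by the catalyst, whose carbinol phenyl group screens the si face of the enal α-carbon so that the diene adds to the re face (4S), and C5 is set relative to C4 by the E geometry of the C5=C10 bond together with the endo position of the formyl group, which places formyl and chain cis (5R). The step needs ortho regiochemistry, endo orientation and face selection: the first should follow from the 1-alkyl terminus and the unhindered C2 outweighing the opposing pull of the C10 methyl, as in 1-vinylcycloalkenes, the second from the absence of the bridging methylene that makes this enal exo-selective with cyclopentadiene, and the third from the catalyst. Only the terminal diene is conjugated and able to reach the s-cis form, so the isolated C8=C9 olefin and the alkyne should stay out of the reaction.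

Step 6
Reactants: 10 (1S,2R)-1,3-dimethyl-2-[(3E)-3-methyloct-3-en-7-yn-1-yl]cyclohex-3-ene-1-carbaldehyde
Product: 11 (1S,2R)-1,3-dimethyl-2-[(3E)-3-methyloct-3-en-7-yn-1-yl]cyclohex-3-ene-1-carboxylic acid
Conditions: NaClO2, NaH2PO4, 2-methyl-2-butene (large excess), t-BuOH/H2O, 0 °C → rt
Reagents that add atoms: sodium chlorite, [Na+].[O-]Cl=O
Why: Pinnick oxidation converts the non-enolisable neopentyl aldehyde to the acid without touching C4, the excess scavenger alkene protecting the two trisubstituted olefins from hypochlorous acid.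

Step 7
Reactants: 11 (1S,2R)-1,3-dimethyl-2-[(3E)-3-methyloct-3-en-7-yn-1-yl]cyclohex-3-ene-1-carboxylic acid
Product: 12 methyl (1S,2R)-1,3-dimethyl-2-[(3E)-3-methyloct-3-en-7-yn-1-yl]cyclohex-3-ene-1-carboxylate
Conditions: MeI, K2CO3, DMF, rt
Reagents that add atoms: iodomethane, CI
Why: O-alkylation of the carboxylate (SN2 at methyl) sidesteps the steric hindrance at the quaternary C4 that would slow acyl-substitution esterification, and the terminal alkyne is not deprotonated by carbonate.

Step 8
Reactants: 12 methyl (1S,2R)-1,3-dimethyl-2-[(3E)-3-methyloct-3-en-7-yn-1-yl]cyclohex-3-ene-1-carboxylate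
Product: 13 methyl (1S,4aS,8aR)-5-(but-3-yn-1-yl)-1,4a,6-trimethyl-1,2,3,4,4a,7,8,8a-octahydronaphthalene-1-carboxylate
Conditions: MeSO3H (2 equiv), CH2Cl2, −20 °C → rt, until olefin isomers have converged
Reagents that add atoms: none
Why: In this cation–olefin (polyene-type) cyclisation of a monocyclic terpenoid diene, Markovnikov protonation of the ring A olefin at C1 gives the tertiary C10 cation, which C9 of the E-trisubstituted olefin captures through a chair-like six-membered transition state with the tether equatorial, so the C9–C10 bond forms trans to the C5 chain (trans-decalin, C10 methyl β, 10S), and the tertiary C8 cation then loses the C9 proton under reversible conditions to the most substituted 8(9)-olefin, the terminal alkyne being too poor a π-nucleophile to take part.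

Step 9
Reactants: 13 methyl (1S,4aS,8aR)-5-(but-3-yn-1-yl)-1,4a,6-trimethyl-1,2,3,4,4a,7,8,8a-octahydronaphthalene-1-carboxylate
Product: 16 methyl (1S,4aS,8aR)-5-[(3E)-5-hydroxy-3-methylpent-3-en-1-yl]-1,4a,6-trimethyl-1,2,3,4,4a,7,8,8a-octahydronaphthalene-1-carboxylate, via alkenyldimethylalane 14 (not isolated), via lithium alkenylaluminate 15 (not isolated)
Conditions: Me3Al (3 equiv), Cp2ZrCl2 (0.25 equiv), CH2Cl2, 0 °C → rt; excess Me3Al evaporated; n-BuLi (1 equiv), THF/hexane, −78 °C; (CH2O)n, −78 °C → rt; aqueous potassium sodium tartrate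
Reagents that add atoms: trimethylaluminium, C[Al](C)C; paraformaldehyde (as formaldehyde), C=O
Why: Negishi zirconium-catalysed methylalumination adds methyl and aluminium syn across the terminal alkyne with the metal at the terminus, and the derived aluminate is hydroxymethylated with retention to give the 13E allylic alcohol, while the tetrasubstituted olefin and the axial neopentyl C19 ester should be too hindered to react.

Step 10
Reactants: 16 methyl (1S,4aS,8aR)-5-[(3E)-5-hydroxy-3-methylpent-3-en-1-yl]-1,4a,6-trimethyl-1,2,3,4,4a,7,8,8a-octahydronaphthalene-1-carboxylate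
Product: 17 methyl (1S,4aS,8aR)-5-[(3E)-5-acetoxy-3-methylpent-3-en-1-yl]-1,4a,6-trimethyl-1,2,3,4,4a,7,8,8a-octahydronaphthalene-1-carboxylate (CNP0206695.1)
Conditions: Ac2O, pyridine, DMAP (cat.), CH2Cl2, 0 °C → rt
Reagents that add atoms: acetic anhydride, CC(=O)OC(C)=O
Why: DMAP-catalysed acylation of the unhindered primary allylic alcohol is fast and leaves every stereocentre and olefin unchanged.

Compound list
1 | geranyl bromide, (2E)-1-bromo-3,7-dimethylocta-2,6-diene | CC(C)=CCC/C(C)=C/CBr | starting material
2 | 1-(trimethylsilyl)propyne | CC#C[Si](C)(C)C | starting material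
3 | 3-lithio-1-(trimethylsilyl)propyne | [Li]CC#C[Si](C)(C)C | intermediate
4 | trimethyl[(5E)-6,10-dimethylundeca-5,9-dien-1-yn-1-yl]silane | CC(C)=CCC/C(C)=C/CCC#C[Si](C)(C)C | intermediate
5 | (2E,6E)-2,6-dimethyl-11-(trimethylsilyl)undeca-2,6-dien-10-yn-1-ol | OC/C(C)=C/CC/C(C)=C/CCC#C[Si](C)(C)C | intermediate
6 | (2E,6E)-2,6-dimethyl-11-(trimethylsilyl)undeca-2,6-dien-10-ynal | O=C/C(C)=C/CC/C(C)=C/CCC#C[Si](C)(C)C | intermediate
7 | trimethyl[(5E,9E)-6,10-dimethyldodeca-5,9,11-trien-1-yn-1-yl]silane | C=C/C(C)=C/CC/C(C)=C/CCC#C[Si](C)(C)C | intermediate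
8 | (5E,9E)-6,10-dimethyldodeca-5,9,11-trien-1-yne | C=C/C(C)=C/CC/C(C)=C/CCC#C | intermediate
9 | methacrolein, 2-methylprop-2-enal | CC(=C)C=O | starting material
10 | (1S,2R)-1,3-dimethyl-2-[(3E)-3-methyloct-3-en-7-yn-1-yl]cyclohex-3-ene-1-carbaldehyde | O=C[C@@]1(C)CCC=C(C)[C@H]1CC/C(C)=C/CCC#C | intermediate
11 | (1S,2R)-1,3-dimethyl-2-[(3E)-3-methyloct-3-en-7-yn-1-yl]cyclohex-3-ene-1-carboxylic acid | OC(=O)[C@@]1(C)CCC=C(C)[C@H]1CC/C(C)=C/CCC#C | intermediate
12 | methyl (1S,2R)-1,3-dimethyl-2-[(3E)-3-methyloct-3-en-7-yn-1-yl]cyclohex-3-ene-1-carboxylate | COC(=O)[C@@]1(C)CCC=C(C)[C@H]1CC/C(C)=C/CCC#C | intermediate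
13 | methyl (1S,4aS,8aR)-5-(but-3-yn-1-yl)-1,4a,6-trimethyl-1,2,3,4,4a,7,8,8a-octahydronaphthalene-1-carboxylate | COC(=O)[C@@]1(C)CCC[C@]2(C)C(CCC#C)=C(C)CC[C@@H]12 | intermediate
14 | methyl (1S,4aS,8aR)-5-[(3E)-4-(dimethylalumanyl)-3-methylbut-3-en-1-yl]-1,4a,6-trimethyl-1,2,3,4,4a,7,8,8a-octahydronaphthalene-1-carboxylate | COC(=O)[C@@]1(C)CCC[C@]2(C)C(CC/C(C)=C/[Al](C)C)=C(C)CC[C@@H]12 | intermediate
15 | lithium butyl(dimethyl)alkenylaluminate derived from 14 | [Li+].COC(=O)[C@@]1(C)CCC[C@]2(C)C(CC/C(C)=C/[Al-](C)(C)CCCC)=C(C)CC[C@@H]12 | intermediate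
16 | methyl (1S,4aS,8aR)-5-[(3E)-5-hydroxy-3-methylpent-3-en-1-yl]-1,4a,6-trimethyl-1,2,3,4,4a,7,8,8a-octahydronaphthalene-1-carboxylate | COC(=O)[C@@]1(C)CCC[C@]2(C)C(CC/C(C)=C/CO)=C(C)CC[C@@H]12 | intermediate
17 | methyl (1S,4aS,8aR)-5-[(3E)-5-acetoxy-3-methylpent-3-en-1-yl]-1,4a,6-trimethyl-1,2,3,4,4a,7,8,8a-octahydronaphthalene-1-carboxylate | COC(=O)[C@@]1(C)CCC[C@]2(C)C(CC/C(C)=C/COC(C)=O)=C(C)CC[C@@H]12 | target

Total step count: 10. Longest linear sequence: 10 steps (1 → 17).

Steps most likely to fail

Step 5. Regiocontrol may erode because the C10 methyl of the diene opposes the ortho preference of the C5 alkyl terminus. The endo preference or the face selection may also be insufficient, and the cationic catalyst may oligomerise the diene. Fallback, from 8 and 9, returning at 11: the cycloaddition is promoted by achiral Me2AlCl in CH2Cl2 at −78 °C and should give the racemic cis adduct F1. Pinnick oxidation under the conditions of step 6 gives the racemic acid F2. This is resolved by fractional crystallisation with (R)-1-phenylethylamine, collecting the (R)-1-phenylethylammonium salt of the (1S,2R)-acid F3 from the crystals or the mother liquor; the (S)-amine serves if the other salt crystallises better. Acidification releases 11. This fallback answers catalyst failure and face selection, not the intrinsic regiochemistry of the diene.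

Step 8. Proton loss from the C8 cation may go to the less substituted positions without full equilibration. The ester carbonyl may also intercept the C10 cation, or some cis-fused closure may occur. Fallback, from 12, returning at 13: ring closure and olefin placement are separated. Brief treatment with ClSO3H in 2-nitropropane at −78 °C, followed by an amine quench, closes ring B under kinetic control. This should give the trans-fused 7-ene isomer F4 and the exocyclic 8(17)-ene isomer F5. The mixture is then carried through a separate acid-mediated olefin migration (p-TsOH·H2O, toluene, 80 °C) to the tetrasubstituted 8(9)-olefin 13.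

Step 9. The organoaluminium or butyllithium may attack the methyl ester, or carbometalation and hydroxymethylation may be incomplete. Fallback, from 13, returning at 16: Markovnikov hydration of the alkyne (Ph3PAuNTf2 cat., aqueous MeOH) gives the methyl ketone F6. Horner–Wadsworth–Emmons olefination with triethyl phosphonoacetate and NaH gives the E-enoate F7, the Z isomer being removed by chromatography. Reduction with i-Bu2AlH at −78 °C should take the unhindered conjugated ethyl ester in preference to the axial neopentyl C19 methyl ester, giving 16.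

Further compounds
F1 | step 5 | racemic cis-1,3-dimethyl-2-[(3E)-3-methyloct-3-en-7-yn-1-yl]cyclohex-3-ene-1-carbaldehyde (both enantiomers) | O=C[C@@]1(C)CCC=C(C)[C@H]1CC/C(C)=C/CCC#C.O=C[C@]1(C)CCC=C(C)[C@@H]1CC/C(C)=C/CCC#C
F2 | step 5 | racemic cis-1,3-dimethyl-2-[(3E)-3-methyloct-3-en-7-yn-1-yl]cyclohex-3-ene-1-carboxylic acid (both enantiomers) | OC(=O)[C@@]1(C)CCC=C(C)[C@H]1CC/C(C)=C/CCC#C.OC(=O)[C@]1(C)CCC=C(C)[C@@H]1CC/C(C)=C/CCC#C
F3 | step 5 | (R)-1-phenylethylammonium (1S,2R)-1,3-dimethyl-2-[(3E)-3-methyloct-3-en-7-yn-1-yl]cyclohex-3-ene-1-carboxylate | [O-]C(=O)[C@@]1(C)CCC=C(C)[C@H]1CC/C(C)=C/CCC#C.C[C@@H]([NH3+])c1ccccc1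
F4 | step 8 | methyl (1S,4aR,5S,8aR)-5-(but-3-yn-1-yl)-1,4a,6-trimethyl-1,2,3,4,4a,5,8,8a-octahydronaphthalene-1-carboxylate (7-ene isomer, 9α-H) | COC(=O)[C@@]1(C)CCC[C@]2(C)[C@@H](CCC#C)C(C)=CC[C@@H]12
F5 | step 8 | methyl (1S,4aR,5S,8aR)-5-(but-3-yn-1-yl)-1,4a-dimethyl-6-methylidenedecahydronaphthalene-1-carboxylate (8(17)-ene isomer, 9α-H) | COC(=O)[C@@]1(C)CCC[C@]2(C)[C@@H](CCC#C)C(=C)CC[C@@H]12
F6 | step 9 | methyl (1S,4aS,8aR)-1,4a,6-trimethyl-5-(3-oxobutyl)-1,2,3,4,4a,7,8,8a-octahydronaphthalene-1-carboxylate | COC(=O)[C@@]1(C)CCC[C@]2(C)C(CCC(C)=O)=C(C)CC[C@@H]12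
F7 | step 9 | methyl (1S,4aS,8aR)-5-[(3E)-5-ethoxy-3-methyl-5-oxopent-3-en-1-yl]-1,4a,6-trimethyl-1,2,3,4,4a,7,8,8a-octahydronaphthalene-1-carboxylate | COC(=O)[C@@]1(C)CCC[C@]2(C)C(CC/C(C)=C/C(=O)OCC)=C(C)CC[C@@H]12
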